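Retrosynthesis: the C11=C12 bond is cut first (Wittig) into a C25 ring A aldehyde and a C15 ring B enynyl phosphonium salt; the ring A chain is cut at C13=C14, C15=C15', C11'=C12' and C7'=C8' (olefinations) back to a C10 α-hydroxy aldehyde, and ring B at C6–C7 (Sonogashira) to an enol triflate and a C6 enynol.
Feature used: in ring A the hydroxyls on C3' and C6' are cis and sit on both sides of the C4'=C5' alkene, so the row O–C3'–C4'=C5'–C6'–O is what remains of a cyclohexa-1,3-diene endoperoxide after O–O reduction; taking the two oxygens away leaves the C3'=C4'–C5'=C6' diene of a safranal-derived ring that already holds C1' with its two methyls and C7'.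
Forward order: the ring A diene is oxygenated with singlet oxygen (the peroxide bridge is the only ring closed in the route; both carbocycles are bought), the O–O bond is reduced, the diol is resolved, C7' is oxidised and the chain is grown C10 → C15 → C20 → C22 → C25; ring B is made from ketoisophorone via an enol triflate and extended to the C15 tributylphosphonium salt; the halves are joined at C11=C12 and the last silyl group is removed.
Stereochemistry: C3'/C6' cis from the suprafacial cycloaddition, their absolute configuration from a lipase resolution; C3 from a yeast ene-reduction followed by substrate-controlled ketone hydrogenation; E alkenes from HWE and Wittig steps, with C9=C10 taken from the (E)-enynol and never ionised.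

Key step: step 3

Assumption (enantiopreference of the lipase): the ring arm C2'–C1' with its gem-dimethyl group is taken as the larger substituent at the C3' carbinol, so the empirical rule for lipases predicts acylation of the (3'S,6'R) enantiomer; if the enzyme prefers the other enantiomer, the recovered diol is the (3'S,6'R) one and Ac2O/pyridine converts it into the same acetate.

Step 1
Reactants: 1 safranal (2,6,6-trimethylcyclohexa-1,3-diene-1-carbaldehyde)
Product: 2 (2,6,6-trimethylcyclohexa-1,3-dien-1-yl)methanol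
Conditions: NaBH4, CeCl3·7H2O, MeOH, 0 °C
Reagents that add atoms: none
Why: Luche reduction delivers hydride to the carbonyl carbon only (1,2-reduction), so the ring diene needed in step 3 should stay untouched.

Step 2
Reactants: 2 (2,6,6-trimethylcyclohexa-1,3-dien-1-yl)methanol
Product: 3 tert-butyldimethyl[(2,6,6-trimethylcyclohexa-1,3-dien-1-yl)methoxy]silane
Conditions: TBSCl, imidazole, DMF, 0 °C to rt
Reagents that add atoms: tert-butyldimethylsilyl chloride, CC(C)(C)[Si](C)(C)Cl
Why: Imidazole-promoted silylation of a primary allylic alcohol is routine, and the silyl ether makes the diene electron-rich, removes the free OH that could steer an ene reaction and masks C7' until step 6.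

Step 3
Reactants: 3 tert-butyldimethyl[(2,6,6-trimethylcyclohexa-1,3-dien-1-yl)methoxy]silane
Product: 4 rac-(1R,4S)-1-{[(tert-butyldimethylsilyl)oxy]methyl}-6,7,7-trimethyl-2,3-dioxabicyclo[2.2.2]oct-5-ene (racemate; the enantiomer carried on is drawn)
Conditions: O2, tetraphenylporphyrin (cat.), white LED light, CH2Cl2, −20 °C
Reagents that add atoms: dioxygen, O=O
Why: Energy transfer from photoexcited tetraphenylporphyrin converts O2 into singlet oxygen, which adds across C3' and C6' of the ring diene in a concerted, suprafacial [4+2] cycloaddition that forms both C–O bonds and moves the alkene to C4'=C5'. The closest known reaction type is the dye-sensitised photooxygenation of cyclohexa-1,3-dienes to bicyclic endoperoxides (α-terpinene to ascaridole). The one new ring, the six-membered 1,2-dioxine that completes the 2,3-dioxabicyclo[2.2.2]oct-5-ene, closes by this cycloaddition, with the carbocycle as the diene and O2 as the two-atom partner. The stereocentres C3' and C6' are fixed relative to each other by delivery of both oxygens to one face of the planar diene, which is why the diol of step 4 is cis; the two faces of achiral 3 are enantiotopic, so 4 forms as a racemate and the absolute configuration is left to step 5. The step needs cycloaddition to outrun the ene reaction at the allylic C–H bonds of the C5' methyl, C2' and C7' groups, and the s-cis geometry locked by the six-membered ring, the electron-rich silyloxymethyl diene, the aprotic solvent and the low temperature favour it. Running it on the C10 ring, before any polyene is present, keeps singlet oxygen away from a chain that would quench it or be oxidised.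

Step 4
Reactants: 4 rac-(1R,4S)-1-{[(tert-butyldimethylsilyl)oxy]methyl}-6,7,7-trimethyl-2,3-dioxabicyclo[2.2.2]oct-5-ene
Product: 5 rac-(1R,4S)-1-{[(tert-butyldimethylsilyl)oxy]methyl}-2,6,6-trimethylcyclohex-2-ene-1,4-diol (racemate; the enantiomer carried on is drawn)
Conditions: thiourea, MeOH, rt
Reagents that add atoms: none
Why: Thiourea reduction of a bicyclic endoperoxide cleaves only the O–O bond under neutral conditions, so both C–O bonds stay in place and the ene-1,4-diol must be cis, while the base-induced Kornblum–DeLaMare isomerisation is avoided.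

Step 5
Reactants: 5 rac-(1R,4S)-1-{[(tert-butyldimethylsilyl)oxy]methyl}-2,6,6-trimethylcyclohex-2-ene-1,4-diol
Product: 6 (1S,4R)-4-{[(tert-butyldimethylsilyl)oxy]methyl}-4-hydroxy-3,5,5-trimethylcyclohex-2-en-1-yl acetate
Conditions: lipase PS (Burkholderia cepacia; immobilised), vinyl acetate, tBuOMe, 30 °C, stopped near half conversion
Reagents that add atoms: vinyl acetate, CC(=O)OC=C
Why: Lipase-catalysed kinetic resolution by irreversible transesterification should acylate only the secondary C3' hydroxyl of the (3'S,6'R) enantiomer (the tertiary OH and the silyl ether are inert), so the acetate carries the absolute configuration of ring A and the unreacted (3'R,6'S) diol is removed by chromatography.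

Step 6
Reactants: 6 (1S,4R)-4-{[(tert-butyldimethylsilyl)oxy]methyl}-4-hydroxy-3,5,5-trimethylcyclohex-2-en-1-yl acetate
Product: 7 (1S,4R)-4-hydroxy-4-(hydroxymethyl)-3,5,5-trimethylcyclohex-2-en-1-yl acetate
Conditions: HF·pyridine, pyridine, THF, 0 °C to rt
Reagents that add atoms: none
Why: Fluoride-mediated desilylation of the primary silyl ether under pyridine-buffered, non-basic conditions should leave the allylic acetate and the tertiary allylic alcohol intact and give no chance for acetyl migration.

Step 7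
Reactants: 7 (1S,4R)-4-hydroxy-4-(hydroxymethyl)-3,5,5-trimethylcyclohex-2-en-1-yl acetate
Product: 8 (1S,4R)-4-formyl-4-hydroxy-3,5,5-trimethylcyclohex-2-en-1-yl acetate
Conditions: IBX, DMSO, rt
Reagents that add atoms: none
Why: IBX oxidation turns the primary alcohol of a primary/tertiary 1,2-diol into the α-hydroxy aldehyde without glycol cleavage, the tertiary OH cannot be oxidised, the secondary allylic OH is masked as the acetate, and C6' bears no hydrogen and cannot epimerise.

Step 8
Reactants: 8 (1S,4R)-4-formyl-4-hydroxy-3,5,5-trimethylcyclohex-2-en-1-yl acetate; 9 diethyl [(2E)-3-cyano-2-methylprop-2-en-1-yl]phosphonate (sold as an E/Z mixture)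
Product: 11 (1S,4R)-4-[(1E,3E)-4-cyano-3-methylbuta-1,3-dien-1-yl]-4-hydroxy-3,5,5-trimethylcyclohex-2-en-1-yl acetate, via phosphonate carbanion sodium salt 10 (not isolated)
Conditions: 9, NaH, THF, 0 °C; then 8, −20 °C to rt
Reagents that add atoms: none
Why: Horner–Wadsworth–Emmons olefination with the vinylogous cyanophosphonate anion, made with the non-nucleophilic base NaH so that the acetate meets no alkoxide reagent and used in excess to cover the free tertiary OH, should form C7'=C8' as the E isomer at the hindered aldehyde, while the C9'=C10' bond equilibrates through the allyl anion mainly to E, any 9'Z isomer being removable after step 9.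

Step 9
Reactants: 11 (1S,4R)-4-[(1E,3E)-4-cyano-3-methylbuta-1,3-dien-1-yl]-4-hydroxy-3,5,5-trimethylcyclohex-2-en-1-yl acetate
Product: 13 (2E,4E)-5-[(1R,4S)-1,4-dihydroxy-2,6,6-trimethylcyclohex-2-en-1-yl]-3-methylpenta-2,4-dienal, via aldimine 12 (not isolated)
Conditions: iBu2AlH, CH2Cl2, −78 to −40 °C; then wet SiO2, 0 °C
Reagents that add atoms: water, O
Why: Reduction of a conjugated nitrile with iBu2AlH stops at the N-aluminium aldimine, which mild hydrolysis turns into the aldehyde (nitrile-to-aldehyde reduction), and the same hydride reductively removes the acetate, which is no longer needed, so the diol aldehyde is reached in one operation.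

Step 10
Reactants: 13 (2E,4E)-5-[(1R,4S)-1,4-dihydroxy-2,6,6-trimethylcyclohex-2-en-1-yl]-3-methylpenta-2,4-dienal; 9 diethyl [(2E)-3-cyano-2-methylprop-2-en-1-yl]phosphonate
Product: 15 (2E,4E,6E,8E)-9-[(1R,4S)-1,4-dihydroxy-2,6,6-trimethylcyclohex-2-en-1-yl]-3,7-dimethylnona-2,4,6,8-tetraenenitrile, via phosphonate carbanion potassium salt 14 (not isolated)
Conditions: 9, KOtBu, THF, 0 °C; then 13, 0 °C to rt
Reagents that add atoms: none
Why: A second Horner–Wadsworth–Emmons reaction adds C12' to C15'; since no ester is left in the substrate, the soluble alkoxide base KOtBu can be used to give the potassium carbanion of the C5 cyanophosphonate in homogeneous THF solution (base and phosphonate in excess, because the two hydroxyls of 13 take up part of the base), and the olefination should form C11'=C12' as the E isomer and C13'=C14' mainly E.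

Step 11
Reactants: 15 (2E,4E,6E,8E)-9-[(1R,4S)-1,4-dihydroxy-2,6,6-trimethylcyclohex-2-en-1-yl]-3,7-dimethylnona-2,4,6,8-tetraenenitrile
Product: 17 (2E,4E,6E,8E)-9-[(1R,4S)-1,4-dihydroxy-2,6,6-trimethylcyclohex-2-en-1-yl]-3,7-dimethylnona-2,4,6,8-tetraenal, via aldimine 16 (not isolated)
Conditions: iBu2AlH, CH2Cl2, −78 °C; then wet SiO2, 0 °C
Reagents that add atoms: water, O
Why: The nitrile-to-aldehyde reduction with iBu2AlH is repeated, the hydride adding once to the nitrile at low temperature and the aldimine being hydrolysed on work-up, and any 13'Z isomer should be separable at this aldehyde stage.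

Step 12
Reactants: 17 (2E,4E,6E,8E)-9-[(1R,4S)-1,4-dihydroxy-2,6,6-trimethylcyclohex-2-en-1-yl]-3,7-dimethylnona-2,4,6,8-tetraenal; 18 diethyl {2-[methoxy(methyl)amino]-2-oxoethyl}phosphonate
Product: 20 (2E,4E,6E,8E,10E)-11-[(1R,4S)-1,4-dihydroxy-2,6,6-trimethylcyclohex-2-en-1-yl]-N-methoxy-N,5,9-trimethylundeca-2,4,6,8,10-pentaenamide, via amide phosphonate carbanion sodium salt 19 (not isolated)
Conditions: 18, NaH, THF, 0 °C; then 17, 0 °C to rt
Reagents that add atoms: none
Why: The Horner–Wadsworth–Emmons reaction of the Weinreb amide phosphonate behaves like that of a phosphonoacetate and should give the new disubstituted C15'=C15 bond with high E selectivity.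

Step 13
Reactants: 20 (2E,4E,6E,8E,10E)-11-[(1R,4S)-1,4-dihydroxy-2,6,6-trimethylcyclohex-2-en-1-yl]-N-methoxy-N,5,9-trimethylundeca-2,4,6,8,10-pentaenamide
Product: 22 (2E,4E,6E,8E,10E)-11-[(1R,4S)-1,4-dihydroxy-2,6,6-trimethylcyclohex-2-en-1-yl]-5,9-dimethylundeca-2,4,6,8,10-pentaenal, via aluminium hemiaminal 21 (not isolated)
Conditions: iBu2AlH, THF, −78 °C; then KNaC4H4O6 (aq.)
Reagents that add atoms: none
Why: Reduction of a Weinreb amide with iBu2AlH stops at the aldehyde level because the chelated tetrahedral aluminium hemiaminal collapses only on aqueous work-up, and the polyene and the two hydroxyls (as aluminium alkoxides) are not affected.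

Step 14
Reactants: 22 (2E,4E,6E,8E,10E)-11-[(1R,4S)-1,4-dihydroxy-2,6,6-trimethylcyclohex-2-en-1-yl]-5,9-dimethylundeca-2,4,6,8,10-pentaenal; 23 2-(triphenylphosphoranylidene)propanal
Product: 24 (2E,4E,6E,8E,10E,12E)-13-[(1R,4S)-1,4-dihydroxy-2,6,6-trimethylcyclohex-2-en-1-yl]-2,7,11-trimethyltrideca-2,4,6,8,10,12-hexaenal
Conditions: toluene, 70 °C, dark
Reagents that add atoms: none
Why: The Wittig reaction of the stabilised formyl ylide under neutral conditions gives the E trisubstituted enal (C13=C14), and the α-methyl enal formed is too hindered to react with a second equivalent of the ylide.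

Step 15
Reactants: 25 ketoisophorone (2,6,6-trimethylcyclohex-2-ene-1,4-dione)
Product: 26 (6R)-2,2,6-trimethylcyclohexane-1,4-dione
Conditions: baker's yeast (Saccharomyces cerevisiae), sucrose, H2O, 30 °C
Reagents that add atoms: none
Why: Baker's yeast reduces the electron-poor C=C bond of the enedione (enzymatic ene-reduction) with hydride delivery to one face of the alkene, which sets C6 as R.

Step 16
Reactants: 26 (6R)-2,2,6-trimethylcyclohexane-1,4-dione
Product: 27 (4R,6R)-4-hydroxy-2,2,6-trimethylcyclohexan-1-one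
Conditions: H2 (5 bar), neutral Raney Ni, MeOH, rt; recrystallisation
Reagents that add atoms: none
Why: Heterogeneous hydrogenation reduces only the unhindered C4 carbonyl (C1 is flanked by a quaternary and a tertiary carbon), and hydrogen arrives from the equatorial side away from the axial C2 methyl, so the existing C6 centre controls C4 and the trans (4R,6R) alcohol should predominate, the cis isomer being removed by crystallisation.

Step 17
Reactants: 27 (4R,6R)-4-hydroxy-2,2,6-trimethylcyclohexan-1-one
Product: 28 (4R,6R)-4-[(tert-butyldimethylsilyl)oxy]-2,2,6-trimethylcyclohexan-1-one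
Conditions: TBSCl, imidazole, DMF, rt
Reagents that add atoms: tert-butyldimethylsilyl chloride, CC(C)(C)[Si](C)(C)Cl
Why: Standard silylation of the secondary alcohol protects it against the strong base of step 18 and the bromination of step 20.

Step 18
Reactants: 28 (4R,6R)-4-[(tert-butyldimethylsilyl)oxy]-2,2,6-trimethylcyclohexan-1-one
Product: 30 (4R)-4-[(tert-butyldimethylsilyl)oxy]-2,6,6-trimethylcyclohex-1-en-1-yl trifluoromethanesulfonate, via lithium enolate 29 (not isolated)
Conditions: LiN(iPr)2, THF, −78 to 0 °C; then PhNTf2, −78 °C to rt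
Reagents that add atoms: N-phenylbis(trifluoromethanesulfonimide), O=S(=O)(N(c1ccccc1)S(=O)(=O)C(F)(F)F)C(F)(F)F
Why: In this enol triflate formation the ketone has a single α-hydrogen (at C6), so LiN(iPr)2 can give only one enolate, which PhNTf2 triflates on oxygen, erasing the C6 stereocentre as intended and leaving C4 untouched.

Step 19
Reactants: 30 (4R)-4-[(tert-butyldimethylsilyl)oxy]-2,6,6-trimethylcyclohex-1-en-1-yl trifluoromethanesulfonate; 31 (2E)-3-methylpent-2-en-4-yn-1-ol
Product: 32 (2E)-5-{(4R)-4-[(tert-butyldimethylsilyl)oxy]-2,6,6-trimethylcyclohex-1-en-1-yl}-3-methylpent-2-en-4-yn-1-ol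
Conditions: Pd(PPh3)4 (cat.), CuI (copper monoiodide, cat.), iPr2NH, DMF, rt
Reagents that add atoms: none
Why: Sonogashira coupling of an alkenyl triflate with a terminal alkyne forms the C6–C7 bond, and since the double bond of the enynol takes no part, its E geometry (the future C9=C10) is carried over unchanged.

Step 20
Reactants: 32 (2E)-5-{(4R)-4-[(tert-butyldimethylsilyl)oxy]-2,6,6-trimethylcyclohex-1-en-1-yl}-3-methylpent-2-en-4-yn-1-ol
Product: 33 {[(1R)-4-[(3E)-5-bromo-3-methylpent-3-en-1-yn-1-yl]-3,5,5-trimethylcyclohex-3-en-1-yl]oxy}(tert-butyl)dimethylsilane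
Conditions: CBr4, PPh3, CH2Cl2, 0 °C
Reagents that add atoms: carbon tetrabromide, BrC(Br)(Br)Br
Why: Appel bromination proceeds by SN2 displacement at the primary carbinol carbon under neutral conditions, so no allyl cation is formed and both the C9=C10 geometry and the silyl ether should survive.

Step 21
Reactants: 33 {[(1R)-4-[(3E)-5-bromo-3-methylpent-3-en-1-yn-1-yl]-3,5,5-trimethylcyclohex-3-en-1-yl]oxy}(tert-butyl)dimethylsilane
Product: 34 tributyl[(2E)-5-{(4R)-4-[(tert-butyldimethylsilyl)oxy]-2,6,6-trimethylcyclohex-1-en-1-yl}-3-methylpent-2-en-4-yn-1-yl]phosphonium bromide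
Conditions: PBu3, EtOAc, rt
Reagents that add atoms: tributylphosphine, CCCCP(CCCC)CCCC
Why: Quaternisation of tributylphosphine by SN2 attack on the primary allylic bromide gives the trialkylphosphonium salt without ionisation, again keeping the C9=C10 bond E.

Step 22
Reactants: 24 (2E,4E,6E,8E,10E,12E)-13-[(1R,4S)-1,4-dihydroxy-2,6,6-trimethylcyclohex-2-en-1-yl]-2,7,11-trimethyltrideca-2,4,6,8,10,12-hexaenal; 34 tributyl[(2E)-5-{(4R)-4-[(tert-butyldimethylsilyl)oxy]-2,6,6-trimethylcyclohex-1-en-1-yl}-3-methylpent-2-en-4-yn-1-yl]phosphonium bromide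
Product: 36 (3R,3'S,6'R)-3-[(tert-butyldimethylsilyl)oxy]-7,8-didehydro-β,ε-carotene-3',6'-diol (all-E), via phosphorus ylide 35 (not isolated)
Conditions: NaOMe, CH2Cl2/MeOH, 0 °C to rt, dark
Reagents that add atoms: none
Why: In this Wittig olefination the allylic tributylphosphonium ylide, unlike its triphenyl analogue, is expected to react with the enal with high E selectivity at C11=C12, and the mild base NaOMe tolerates the free hydroxyls of 24 and should leave the C9=C10 geometry alone.

Step 23
Reactants: 36 (3R,3'S,6'R)-3-[(tert-butyldimethylsilyl)oxy]-7,8-didehydro-β,ε-carotene-3',6'-diol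
Product: 37 (3R,3'S,6'R)-7,8-didehydro-β,ε-carotene-3,3',6'-triol (all-E; the target)
Conditions: Bu4NF, THF, 0 °C to rt, dark
Reagents that add atoms: none
Why: Fluoride-mediated cleavage of the secondary silyl ether under basic, non-acidic conditions spares the acid-labile tertiary bis-allylic C6' alcohol and the polyene.

Compound list
1 | safranal (2,6,6-trimethylcyclohexa-1,3-diene-1-carbaldehyde) | CC1=C(C=O)C(C)(C)CC=C1 | starting material
2 | (2,6,6-trimethylcyclohexa-1,3-dien-1-yl)methanol | CC1=C(CO)C(C)(C)CC=C1 | intermediate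
3 | tert-butyldimethyl[(2,6,6-trimethylcyclohexa-1,3-dien-1-yl)methoxy]silane | CC1=C(CO[Si](C)(C)C(C)(C)C)C(C)(C)CC=C1 | intermediate
4 | rac-(1R,4S)-1-{[(tert-butyldimethylsilyl)oxy]methyl}-6,7,7-trimethyl-2,3-dioxabicyclo[2.2.2]oct-5-ene (racemate; enantiomer carried on drawn) | CC1=C[C@@H]2CC(C)(C)[C@@]1(CO[Si](C)(C)C(C)(C)C)OO2 | intermediate
5 | rac-(1R,4S)-1-{[(tert-butyldimethylsilyl)oxy]methyl}-2,6,6-trimethylcyclohex-2-ene-1,4-diol (racemate; enantiomer carried on drawn) | CC1=C[C@@H](O)CC(C)(C)[C@]1(O)CO[Si](C)(C)C(C)(C)C | intermediate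
6 | (1S,4R)-4-{[(tert-butyldimethylsilyl)oxy]methyl}-4-hydroxy-3,5,5-trimethylcyclohex-2-en-1-yl acetate | CC1=C[C@@H](OC(C)=O)CC(C)(C)[C@]1(O)CO[Si](C)(C)C(C)(C)C | intermediate
7 | (1S,4R)-4-hydroxy-4-(hydroxymethyl)-3,5,5-trimethylcyclohex-2-en-1-yl acetate | CC1=C[C@@H](OC(C)=O)CC(C)(C)[C@]1(O)CO | intermediate
8 | (1S,4R)-4-formyl-4-hydroxy-3,5,5-trimethylcyclohex-2-en-1-yl acetate | CC1=C[C@@H](OC(C)=O)CC(C)(C)[C@]1(O)C=O | intermediate
9 | diethyl [(2E)-3-cyano-2-methylprop-2-en-1-yl]phosphonate (sold as an E/Z mixture; E isomer drawn) | CCOP(=O)(OCC)C/C(C)=C/C#N | starting material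
10 | sodium salt of the carbanion of 9 (delocalised; no fixed alkene geometry) | [Na+].CCOP(=O)(OCC)[CH-]C(C)=CC#N | intermediate (not isolated)
11 | (1S,4R)-4-[(1E,3E)-4-cyano-3-methylbuta-1,3-dien-1-yl]-4-hydroxy-3,5,5-trimethylcyclohex-2-en-1-yl acetate | CC1=C[C@@H](OC(C)=O)CC(C)(C)[C@]1(O)/C=C/C(C)=C/C#N | intermediate
12 | (2E,4E)-5-[(1R,4S)-1,4-dihydroxy-2,6,6-trimethylcyclohex-2-en-1-yl]-3-methylpenta-2,4-dien-1-imine (aluminium-bound in the flask; drawn as the free imine) | CC1=C[C@@H](O)CC(C)(C)[C@]1(O)/C=C/C(C)=C/C=N | intermediate (not isolated)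
13 | (2E,4E)-5-[(1R,4S)-1,4-dihydroxy-2,6,6-trimethylcyclohex-2-en-1-yl]-3-methylpenta-2,4-dienal | CC1=C[C@@H](O)CC(C)(C)[C@]1(O)/C=C/C(C)=C/C=O | intermediate
14 | potassium salt of the carbanion of 9 (delocalised; no fixed alkene geometry) | [K+].CCOP(=O)(OCC)[CH-]C(C)=CC#N | intermediate (not isolated)
15 | (2E,4E,6E,8E)-9-[(1R,4S)-1,4-dihydroxy-2,6,6-trimethylcyclohex-2-en-1-yl]-3,7-dimethylnona-2,4,6,8-tetraenenitrile | CC1=C[C@@H](O)CC(C)(C)[C@]1(O)/C=C/C(C)=C/C=C/C(C)=C/C#N | intermediate
16 | (2E,4E,6E,8E)-9-[(1R,4S)-1,4-dihydroxy-2,6,6-trimethylcyclohex-2-en-1-yl]-3,7-dimethylnona-2,4,6,8-tetraen-1-imine (aluminium-bound in the flask; drawn as the free imine) | CC1=C[C@@H](O)CC(C)(C)[C@]1(O)/C=C/C(C)=C/C=C/C(C)=C/C=N | intermediate (not isolated)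
17 | (2E,4E,6E,8E)-9-[(1R,4S)-1,4-dihydroxy-2,6,6-trimethylcyclohex-2-en-1-yl]-3,7-dimethylnona-2,4,6,8-tetraenal | CC1=C[C@@H](O)CC(C)(C)[C@]1(O)/C=C/C(C)=C/C=C/C(C)=C/C=O | intermediate
18 | diethyl {2-[methoxy(methyl)amino]-2-oxoethyl}phosphonate | CCOP(=O)(OCC)CC(=O)N(C)OC | starting material
19 | sodium salt of the carbanion of 18 | [Na+].CCOP(=O)(OCC)[CH-]C(=O)N(C)OC | intermediate (not isolated)
20 | (2E,4E,6E,8E,10E)-11-[(1R,4S)-1,4-dihydroxy-2,6,6-trimethylcyclohex-2-en-1-yl]-N-methoxy-N,5,9-trimethylundeca-2,4,6,8,10-pentaenamide | CC1=C[C@@H](O)CC(C)(C)[C@]1(O)/C=C/C(C)=C/C=C/C(C)=C/C=C/C(=O)N(C)OC | intermediate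
21 | tetrahedral N-methoxy-N-methyl hemiaminal from 20 (aluminium-bound in the flask; drawn as the free carbinolamine) | CC1=C[C@@H](O)CC(C)(C)[C@]1(O)/C=C/C(C)=C/C=C/C(C)=C/C=C/C(O)N(C)OC | intermediate (not isolated)
22 | (2E,4E,6E,8E,10E)-11-[(1R,4S)-1,4-dihydroxy-2,6,6-trimethylcyclohex-2-en-1-yl]-5,9-dimethylundeca-2,4,6,8,10-pentaenal | CC1=C[C@@H](O)CC(C)(C)[C@]1(O)/C=C/C(C)=C/C=C/C(C)=C/C=C/C=O | intermediate
23 | 2-(triphenylphosphoranylidene)propanal | CC(C=O)=P(c1ccccc1)(c1ccccc1)c1ccccc1 | starting material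
24 | (2E,4E,6E,8E,10E,12E)-13-[(1R,4S)-1,4-dihydroxy-2,6,6-trimethylcyclohex-2-en-1-yl]-2,7,11-trimethyltrideca-2,4,6,8,10,12-hexaenal | CC1=C[C@@H](O)CC(C)(C)[C@]1(O)/C=C/C(C)=C/C=C/C(C)=C/C=C/C=C(C)/C=O | intermediate
25 | ketoisophorone (2,6,6-trimethylcyclohex-2-ene-1,4-dione) | CC1=CC(=O)CC(C)(C)C1=O | starting material
26 | (6R)-2,2,6-trimethylcyclohexane-1,4-dione | C[C@@H]1CC(=O)CC(C)(C)C1=O | intermediate
27 | (4R,6R)-4-hydroxy-2,2,6-trimethylcyclohexan-1-one | C[C@@H]1C[C@@H](O)CC(C)(C)C1=O | intermediate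
28 | (4R,6R)-4-[(tert-butyldimethylsilyl)oxy]-2,2,6-trimethylcyclohexan-1-one | C[C@@H]1C[C@@H](O[Si](C)(C)C(C)(C)C)CC(C)(C)C1=O | intermediate
29 | lithium (4R)-4-[(tert-butyldimethylsilyl)oxy]-2,6,6-trimethylcyclohex-1-en-1-olate | [Li+].[O-]C1=C(C)C[C@@H](O[Si](C)(C)C(C)(C)C)CC1(C)C | intermediate (not isolated)
30 | (4R)-4-[(tert-butyldimethylsilyl)oxy]-2,6,6-trimethylcyclohex-1-en-1-yl trifluoromethanesulfonate | FC(F)(F)S(=O)(=O)OC1=C(C)C[C@@H](O[Si](C)(C)C(C)(C)C)CC1(C)C | intermediate
31 | (2E)-3-methylpent-2-en-4-yn-1-ol | OC/C=C(\C)C#C | starting material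
32 | (2E)-5-{(4R)-4-[(tert-butyldimethylsilyl)oxy]-2,6,6-trimethylcyclohex-1-en-1-yl}-3-methylpent-2-en-4-yn-1-ol | OC/C=C(\C)C#CC1=C(C)C[C@@H](O[Si](C)(C)C(C)(C)C)CC1(C)C | intermediate
33 | {[(1R)-4-[(3E)-5-bromo-3-methylpent-3-en-1-yn-1-yl]-3,5,5-trimethylcyclohex-3-en-1-yl]oxy}(tert-butyl)dimethylsilane | BrC/C=C(\C)C#CC1=C(C)C[C@@H](O[Si](C)(C)C(C)(C)C)CC1(C)C | intermediate
34 | tributyl[(2E)-5-{(4R)-4-[(tert-butyldimethylsilyl)oxy]-2,6,6-trimethylcyclohex-1-en-1-yl}-3-methylpent-2-en-4-yn-1-yl]phosphonium bromide | [Br-].CCCC[P+](CCCC)(CCCC)C/C=C(\C)C#CC1=C(C)C[C@@H](O[Si](C)(C)C(C)(C)C)CC1(C)C | intermediate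
35 | ylide of 34: tributyl[(2E)-5-{(4R)-4-[(tert-butyldimethylsilyl)oxy]-2,6,6-trimethylcyclohex-1-en-1-yl}-3-methylpent-2-en-4-yn-1-ylidene]phosphorane | CCCCP(CCCC)(CCCC)=C/C=C(\C)C#CC1=C(C)C[C@@H](O[Si](C)(C)C(C)(C)C)CC1(C)C | intermediate (not isolated)
36 | (3R,3'S,6'R)-3-[(tert-butyldimethylsilyl)oxy]-7,8-didehydro-β,ε-carotene-3',6'-diol (all-E) | CC1=C[C@@H](O)CC(C)(C)[C@]1(O)/C=C/C(C)=C/C=C/C(C)=C/C=C/C=C(C)/C=C/C=C(\C)C#CC1=C(C)C[C@@H](O[Si](C)(C)C(C)(C)C)CC1(C)C | intermediate
37 | (3R,3'S,6'R)-7,8-didehydro-β,ε-carotene-3,3',6'-triol (all-E) | CC1=C[C@@H](O)CC(C)(C)[C@]1(O)/C=C/C(C)=C/C=C/C(C)=C/C=C/C=C(C)/C=C/C=C(\C)C#CC1=C(C)C[C@@H](O)CC1(C)C | target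

Total step count: 23. Longest linear sequence: 16 steps (steps 1 to 14, then 22 and 23); the ring B branch (steps 15 to 21) joins at step 22.

Steps most likely to fail

Step 5. The enzyme may discriminate poorly between the enantiomers of the hindered cis-diol, or acylate it too slowly, which would leave ring A with low enantiomeric purity. The fallback is a classical resolution that sets out from racemic 5. The secondary hydroxyl is esterified with (S)-O-methylmandelic acid (DCC, DMAP, CH2Cl2) and the two diastereomeric esters are separated on silica. The ester of the wanted series, (1S,4R)-4-{[(tert-butyldimethylsilyl)oxy]methyl}-4-hydroxy-3,5,5-trimethylcyclohex-2-en-1-yl (2S)-2-methoxy-2-phenylacetate F1, is methanolysed (K2CO3, MeOH) to the enantiopure diol (1R,4S)-1-{[(tert-butyldimethylsilyl)oxy]methyl}-2,6,6-trimethylcyclohex-2-ene-1,4-diol F2. Ac2O/pyridine then acetylates only its secondary hydroxyl, and the material rejoins the route at 6.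

Step 8. The alkoxide of the tertiary α-hydroxy aldehyde may undergo α-ketol rearrangement (ring expansion) or acetyl migration faster than the neopentyl-type carbonyl is olefinated. The fallback sets out from 8 and avoids strong base at the aldehyde stage. A neutral Wittig reaction with the stabilised ylide 1-(triphenylphosphoranylidene)propan-2-one (toluene, 90 °C) should give the E-enone (1S,4R)-4-hydroxy-3,5,5-trimethyl-4-[(1E)-3-oxobut-1-en-1-yl]cyclohex-2-en-1-yl acetate F3. A Horner–Wadsworth–Emmons reaction of this methyl ketone with the anion of diethyl cyanomethylphosphonate (NaH, THF) then builds the C9'=C10' bond and comes back to the route at nitrile 11, the 9'Z isomer being separated as in the main line.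

Step 22. E selectivity at the new C11=C12 bond may erode, and the C9=C10 bond may isomerise through the delocalised ylide. This cannot be repaired afterwards by thermal or iodine isomerisation, because the enyne end of such polyenes equilibrates towards the 9Z form. The fallback sets out from bromide 33. A Michaelis–Arbuzov reaction with P(OEt)3 (90 °C) gives diethyl [(2E)-5-{(4R)-4-[(tert-butyldimethylsilyl)oxy]-2,6,6-trimethylcyclohex-1-en-1-yl}-3-methylpent-2-en-4-yn-1-yl]phosphonate F4. Deprotonated with KOtBu (THF, −30 °C), it is then used in a Horner–Wadsworth–Emmons reaction with aldehyde 24, which has the thermodynamic E preference of phosphonate olefinations and rejoins the route at 36.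

Further compounds
F1 | step 5 | (1S,4R)-4-{[(tert-butyldimethylsilyl)oxy]methyl}-4-hydroxy-3,5,5-trimethylcyclohex-2-en-1-yl (2S)-2-methoxy-2-phenylacetate | CC1=C[C@@H](OC(=O)[C@@H](OC)c2ccccc2)CC(C)(C)[C@]1(O)CO[Si](C)(C)C(C)(C)C
F2 | step 5 | (1R,4S)-1-{[(tert-butyldimethylsilyl)oxy]methyl}-2,6,6-trimethylcyclohex-2-ene-1,4-diol (single enantiomer) | CC1=C[C@@H](O)CC(C)(C)[C@]1(O)CO[Si](C)(C)C(C)(C)C
F3 | step 8 | (1S,4R)-4-hydroxy-3,5,5-trimethyl-4-[(1E)-3-oxobut-1-en-1-yl]cyclohex-2-en-1-yl acetate | CC1=C[C@@H](OC(C)=O)CC(C)(C)[C@]1(O)/C=C/C(C)=O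
F4 | step 22 | diethyl [(2E)-5-{(4R)-4-[(tert-butyldimethylsilyl)oxy]-2,6,6-trimethylcyclohex-1-en-1-yl}-3-methylpent-2-en-4-yn-1-yl]phosphonate | CCOP(=O)(OCC)C/C=C(\C)C#CC1=C(C)C[C@@H](O[Si](C)(C)C(C)(C)C)CC1(C)C
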